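**Remark on the chemistry (assumption):** the recombinant E. coli strains that express toluene dioxygenase (todC1C2BA) and the cis-dihydrodiol dehydrogenase (todD) are treated as available biocatalysts, not as synthetic steps. The diol written O[C@@H]1C(Br)=CC=C(Br)[C@@H]1O has the descriptors (1S,2R), which for this symmetric compound is the cis, meso isomer, so no structure needed correction.

Locants used throughout: ring A has C1 (OH), C2 and C4 (Br), C6 (ether O). Ring B has C1' (OH), C2' (ether O), C3' and C6' (Br).

## Structural features

The target is an achiral diaryl ether: two benzene rings, ring A and ring B, are joined through one oxygen, and each ring carries a free hydroxyl on the carbon next to that oxygen. Ring A is a phenol (C1–OH) with bromine at C2 and C4 and the ether oxygen at C6. Ring B is a phenol (C1'–OH) with the ether oxygen at C2' and bromine at C3' and C6', which makes it a catechol mono-aryl ether whose two oxygens are flanked by two para-related bromines. The target has no stereocentres; the only ones in the route are the two adjacent, mutually cis carbinol carbons of the dihydrodiol intermediate, and they are erased when ring B is rearomatized. The four C–Br bonds rule out hydrogenation, dissolving metals, halogen–metal exchange and most palladium chemistry, the catechol stage is sensitive to oxidation, and a ring A phenoxide heated with base could displace the C3' bromine and close a brominated dibenzo-1,4-dioxin, which is a safety concern as well as a yield concern. The real difficulty is ring B: bromine sits at both positions ortho to the oxygens (C3' and C6'), whereas electrophilic bromination of a catechol or a 2-aryloxyphenol goes para to oxygen (C4' and C5'), and only one of the two neighbouring oxygens may be arylated. The key step exploits the fact that ring B is 1,4-dibromobenzene in which one of its two equivalent CH–CH edges, C1'–C2', bears both oxygens, so a dioxygenase can form both C–O bonds on that edge in one event. The hydroxyl of ring A is carried as a formyl group, which also activates C6 for the ether-forming substitution.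

## Logic of the disconnections

**8 back to 6 (through 7).** The C1–O bond of ring A is cut and replaced by a C1–CHO bond: 8 arises from 7 by loss of the formyl group, and 7 from 6 by insertion of oxygen into the aryl–carbonyl bond. The cut is made here because the formyl group in 6 is the activating group that makes the ether bond accessible by substitution, and, unlike a halogen or a free hydroxyl at C1, it can neither leave nor attack. The gain is that the last step only unmasks a phenol. The demand on the forward step is that the aryl group, not hydrogen, migrates in the peracid adduct, and that the formate is cleaved without heating a phenoxide next to the C3' bromine.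

**6 back to 4 and 5.** The ether bond O–C6 (ring A side) is cut. This separates the two rings into a commercial electrophile, 5, whose fluorine is ortho to the formyl group, and a symmetric nucleophile, 4, whose two oxygens are equivalent. The gain is full convergence with no regiochemical question on ring B. The demands are that the substitution stops after one oxygen has reacted, that fluoride is displaced in preference to the two activated bromides of 5, and that air is excluded.

**4 back to 2 (through 3).** No skeletal bond is cut; two hydrogens are returned to C1' and C2', which takes the aromatic ring back to the diene diol 2, with 3 as the keto tautomer in between. The reason is that 2 is at the oxidation level that an arene dioxygenase delivers. The demand is a dehydrogenation that never exposes 2 to acid, because loss of water instead of hydrogen would throw away one of the two oxygens.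

**2 back to 1.** Both C–O bonds, C1'–O and C2'–O, are cut at once. This leads to 1, a commercial arene that already holds the two bromines in the correct para relationship. The gain is that the ortho,ortho'-dibromo dioxygen pattern needs no directing groups and no bromination chemistry. The demand is that the enzyme accepts a poorly soluble para-disubstituted benzene and that 2 is isolated under neutral to slightly basic conditions.

## Other disconnections considered

**Alternative 1:** The cut is at the C2'–O ether bond and at the C1'–O bond, the latter masked as a C–B bond.
- **Forward key step:** fluoride (CsF) would release 3,6-dibromobenzyne A4 from 3,6-dibromo-2-(trimethylsilyl)phenyl trifluoromethanesulfonate A3. The B–O bond of 2-(3,5-dibromo-2-methoxyphenoxy)-4,4,5,5-tetramethyl-1,3,2-dioxaborolane A2 (the pinacol borate of 3,5-dibromo-2-methoxyphenol A1) would add across the strained triple bond to give 2-[3,6-dibromo-2-(3,5-dibromo-2-methoxyphenoxy)phenyl]-4,4,5,5-tetramethyl-1,3,2-dioxaborolane A5. Oxidation of the C–B bond and O-demethylation would then lead to 8.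
- **In its favour:** A4 is symmetric, so it matches the chosen plan in having no regiochemical question on ring B. It is better than the chosen plan in that the two oxygens of ring B are different from the outset (one arrives as the ether, the other as boron), so no mono-arylation of a catechol has to be controlled. It needs no fermentation.
- **Against it here:** A3 has to be built over several steps in which silylation and metalation chemistry must coexist with two aryl bromides. The aryl anion or ate complex formed after the oxygen has added sits ortho to a bromine and could expel bromide to give a second aryne. Aryne insertion into a B–O bond is far less established than insertion into other element–element bonds, so protonation to an ether lacking the C1' oxygen is a plausible leak.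
- **Comparison:** on structure the two plans are equal (symmetry). On mechanism the chosen plan rests on the intrinsic cis-1,2-delivery of an enzyme, the alternative on a less secure insertion. On step economy the alternative is clearly longer, since two steps follow its key step and several precede it.

**Alternative 2:** The cut is at both phenolic C–O bonds, C1–O and C1'–O, each traced back to a C–CHO bond.
- **Forward key step:** 2,4-dibromo-6-(3,6-dibromo-2-formylphenoxy)benzaldehyde A7 would be assembled from 5 and 3,6-dibromo-2-hydroxybenzaldehyde A6 by the same fluoride displacement. A peracid would oxidize A7 twice to 2,4-dibromo-6-(3,6-dibromo-2-formyloxyphenoxy)phenyl formate A8, and hydrolysis would give 8.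
- **In its favour:** A6 has a single hydroxyl, so over-arylation cannot occur, and no air-sensitive catechol is handled; on both points it is better than the chosen plan. It is fully chemical, and with A6 one formylation away from a commercial dibromophenol its step count is equal to or slightly lower than that of the chosen plan.
- **Against it here:** aryl migration has to win over hydride migration twice instead of once. In A7 the only donor, the ether oxygen, is shared between two formyl-bearing rings, so each migrating ring is poorer than ring A of 6. The phenoxide of A6 is conjugated to its own formyl group and flanked by two substituents, which makes it a weaker nucleophile than the catecholate. The 3',6'-dibromo pattern is not created but has to be bought and then formylated at the crowded position between hydroxyl and bromine.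
- **Comparison:** the mechanism is of the same type as the last step of the chosen plan, with the demand doubled. The chosen plan is ahead in the origin of the ring B pattern; the alternative is ahead in chemoselectivity of the ether formation.

**Alternative 3:** The cut is at the two C–Br bonds of ring B together with its aromaticity.
- **Forward key step:** 2-(3,5-dibromo-2-methoxyphenoxy)cyclohex-2-en-1-one A9 (reachable from A1 and a six-membered 2,3-epoxy ketone by ring opening and loss of water) would be treated with three equivalents of bromine. Bromination at C3 and C6, loss of HBr and enolization would give 3,6-dibromo-2-(3,5-dibromo-2-methoxyphenoxy)phenol A10, and BBr3 would then free 8.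
- **In its favour:** it uses bulk reagents, no enzyme and no organometallics, so on reagent access and scale-up it is better than the chosen plan. The step count is about equal. The ring A oxygen is methylated, so there is no mono-arylation question.
- **Against it here:** all positional control comes from enol and enone reactivity. Bromine has to enter at the enol ether carbon C3 and at the alpha' carbon C6 and nowhere else. Once the ring has aromatized, the position para to the new hydroxyl (C4') is its most nucleophilic site, so over-bromination competes with the third equivalent, and the free positions of ring A ortho and para to the aryloxy oxygen are exposed as well. A demethylation step is added.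
- **Comparison:** on structure the chosen plan is ahead because the bromine pattern is bought in 1 and fixed by symmetry, and no electrophilic bromination occurs anywhere. On mechanism, kinetic control of three brominations stands against acceptance of a substrate by an enzyme. On step economy the two are equal.

Key step: step 1

## Route

**Step 1**
Reactants: 1 1,4-dibromobenzene
Product: 2 cis-3,6-dibromocyclohexa-3,5-diene-1,2-diol (meso, 1R,2S)
Conditions: whole cells of recombinant E. coli expressing toluene dioxygenase (TodC1C2BA; e.g. JM109(pDTG601), IPTG-induced), glucose feed, air, phosphate buffer pH 7.2, 30 °C; 1 supplied as a solution in liquid paraffin; work-up at pH 8, EtOAc, cold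
Reagents that add atoms: dioxygen, O=O
Why: This is a Rieske-type non-heme iron dioxygenation, the toluene dioxygenase cis-dihydroxylation that is established for monohalobenzenes and for para-dihalobenzenes. Two electrons from NADH reach the oxygenase through its reductase and ferredoxin, dioxygen is activated at the mononuclear iron site, and both oxygen atoms are passed to two neighbouring ring carbons from the same face, so the C1'–O and C2'–O bonds form together and the arene becomes a diene diol. No ring is closed. The two new stereocentres, C1 and C2 of 2, are cis because both oxygens come from one iron-bound dioxygen molecule. Since a mirror plane of 1 bisects the attacked edge, the product is the meso compound whichever face the enzyme uses, so enantioselectivity is not required. The selectivity that is required is the choice of ring edge: the enzyme oxidizes an unsubstituted CH=CH bond next to a halogen and not a C(Br)=CH bond, and the two CH=CH edges of 1 are identical by symmetry, so only the 3,6-dibromo-1,2-diol can arise. Isolation is kept at pH 7 or above and cold, because acid would cause loss of water with rearomatization and so remove one of the two oxygens.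

**Step 2**
Reactants: 2 cis-3,6-dibromocyclohexa-3,5-diene-1,2-diol
Product: 4 3,6-dibromobenzene-1,2-diol (3,6-dibromocatechol), via 2,5-dibromo-6-hydroxycyclohexa-2,4-dien-1-one 3 (not isolated)
Conditions: resting cells of recombinant E. coli expressing the NAD+-dependent cis-dihydrodiol dehydrogenase TodD (e.g. JM109(pDTG602)), phosphate buffer pH 7.0, 30 °C, air; then ascorbic acid, pH 4, EtOAc
Reagents that add atoms: none
Why: This is an enzymatic dehydrogenative aromatization of an arene cis-dihydrodiol, the second reaction of the toluene pathway: hydride passes from one carbinol carbon to NAD+ to give ketol 3, whose enolization is aromatization to 4. No acid is present, so both oxygens are kept and the C–Br bonds are untouched; because 2 is meso, either carbinol carbon leads to the same catechol and both stereocentres disappear. Respiration of the cells returns NADH to NAD+.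

**Step 3**
Reactants: 4 3,6-dibromobenzene-1,2-diol; 5 2,4-dibromo-6-fluorobenzaldehyde
Product: 6 2,4-dibromo-6-(3,6-dibromo-2-hydroxyphenoxy)benzaldehyde
Conditions: 4 (1.5 equiv), K2CO3, DMF (degassed), N2, 60 °C
Reagents that add atoms: none
Why: This is a nucleophilic aromatic substitution by addition–elimination: the monophenoxide of 4 adds at C6 of 5, where fluorine is ortho to the formyl group, and fluoride leaves much faster than either bromide. The two oxygens of 4 are equivalent, so either gives the same ether and a Smiles shift of ring A between them would be degenerate; an excess of 4 and the hindered, hydrogen-bonded second hydroxyl should hold the reaction at mono-arylation. Ring A has no leaving group next to the new ether carbon, so closure to a dibenzo-1,4-dioxin is not possible at this stage.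

**Step 4**
Reactants: 6 2,4-dibromo-6-(3,6-dibromo-2-hydroxyphenoxy)benzaldehyde
Product: 8 2,4-dibromo-6-(3,6-dibromo-2-hydroxyphenoxy)phenol (the target), via 2,4-dibromo-6-(3,6-dibromo-2-hydroxyphenoxy)phenyl formate 7 (not isolated)
Conditions: mCPBA, CH2Cl2, 0 °C to rt; aq. Na2S2O3 wash; then MeOH, cat. HCl, rt
Reagents that add atoms: mCPBA (3-chloroperoxybenzoic acid), O=C(OO)c1cccc(Cl)c1
Why: This is a Dakin-type Baeyer–Villiger oxidation: the peracid adds to the formyl group and in the Criegee adduct the aryl group, which carries an ortho aryloxy donor and two ortho substituents, migrates to oxygen to give formate 7. Acid-catalysed methanolysis then frees the phenol without ever generating a phenoxide next to the C3' bromine, so dioxin closure is avoided. The electron-poor ring B phenol and the C–Br bonds should be inert to the peracid.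

## Compound list

1 | 1,4-dibromobenzene | Brc1ccc(Br)cc1 | starting material
2 | cis-3,6-dibromocyclohexa-3,5-diene-1,2-diol (meso, 1R,2S) | O[C@@H]1C(Br)=CC=C(Br)[C@@H]1O | intermediate
3 | 2,5-dibromo-6-hydroxycyclohexa-2,4-dien-1-one (keto tautomer of 4; one transient stereocentre at C6, configuration not assigned, lost on enolization) | O=C1C(Br)=CC=C(Br)C1O | intermediate (not isolated)
4 | 3,6-dibromobenzene-1,2-diol (3,6-dibromocatechol) | Oc1c(Br)ccc(Br)c1O | intermediate
5 | 2,4-dibromo-6-fluorobenzaldehyde | O=Cc1c(F)cc(Br)cc1Br | starting material
6 | 2,4-dibromo-6-(3,6-dibromo-2-hydroxyphenoxy)benzaldehyde | O=Cc1c(Br)cc(Br)cc1Oc1c(Br)ccc(Br)c1O | intermediate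
7 | 2,4-dibromo-6-(3,6-dibromo-2-hydroxyphenoxy)phenyl formate | O=COc1c(Br)cc(Br)cc1Oc1c(Br)ccc(Br)c1O | intermediate (not isolated)
8 | 2,4-dibromo-6-(3,6-dibromo-2-hydroxyphenoxy)phenol (no stereocentres) | Oc1c(Br)cc(Br)cc1Oc1c(Br)ccc(Br)c1O | target

## Step count and least certain steps

Total step count: 4. Longest linear sequence: 4 steps (1 → 2 → 4 → 6 → 8); 5 enters at step 3. Steps 1 and 2 could be merged into one fermentation with a strain expressing both enzymes, at the price of exposing the dioxygenase cells to the catechol.

**Step 1 (key step).**
- **Most likely to go wrong:** low throughput, because crystalline 1 is poorly available to cells in water and para-disubstituted benzenes are turned over more slowly than monosubstituted ones. Acid- or heat-induced loss of water during isolation is the second risk.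
- **Fallback:** it sets out from 1 and returns at 4, bypassing 2 and 3, and replaces the enzymatic oxygenation with two chemical oxygenations. Deprotonation of 1 ortho to bromine with LiN(i-Pr)2 in THF at −78 °C and trapping with B(OMe)3 would give dimethyl (2,5-dibromophenyl)boronate F1. H2O2 in AcOH would oxidize it in the same flask to 2,5-dibromophenol F2. ortho-Formylation of F2 at its only free ortho position (MgCl2, Et3N, paraformaldehyde, MeCN, reflux) would give 3,6-dibromo-2-hydroxybenzaldehyde F3, the same compound as A6. A classical Dakin oxidation (H2O2, aq. NaOH, 0 °C to rt, N2) would pass through 3,6-dibromo-2-hydroxyphenyl formate F4 to 4.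

**Step 2.**
- **Most likely to go wrong:** poor acceptance of a diol substituted at both C3 and C6 by the dehydrogenase, slow dehydration of the substrate in the cell suspension, and autoxidation of the catechol in aerated neutral buffer.
- **Fallback:** it sets out from 2 and returns at 4 through 3, now formed as the racemate, and replaces the enzyme with an activated-DMSO oxidation (SO3·pyridine, DMSO, i-Pr2NEt, CH2Cl2, 0 °C). Oxidation of one allylic carbinol gives 3, which enolizes to 4 in the basic medium. The ortho positions of 4 are blocked, so the sulfonium reagent has no ring carbon to attack, and a wash with aqueous Na2S2O4 would return any over-oxidized material to the catechol level. No compound outside the list is made.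

**Step 3.**
- **Most likely to go wrong:** a second arylation of the remaining hydroxyl, oxidative degradation of the catecholate if air enters, and substitution at the bromine-bearing carbons of 5 if the hindered phenoxide needs more heat.
- **Fallback:** it sets out from 4 and returns at 8, masking one oxygen before the coupling. Mono-O-methylation of 4 (MeI, one equivalent, K2CO3, acetone; 4 is symmetric, so only one mono-ether exists) would give 3,6-dibromo-2-methoxyphenol F5. Its phenoxide and 5 (K2CO3, DMF, 60–80 °C) would give 2,4-dibromo-6-(3,6-dibromo-2-methoxyphenoxy)benzaldehyde F6. mCPBA would convert F6 into 2,4-dibromo-6-(3,6-dibromo-2-methoxyphenoxy)phenyl formate F7, and acid-catalysed methanolysis would give 2,4-dibromo-6-(3,6-dibromo-2-methoxyphenoxy)phenol F8. BBr3 in CH2Cl2 (−78 to 0 °C) would cleave the methyl ether to 8 and leave the diaryl ether intact.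

**Step 4.**
- **Most likely to go wrong:** hydride migration competing with aryl migration in the peracid adduct, which diverts material to the carboxylic acid, and slow oxygen insertion because two bromines make the migrating ring electron-poor.
- **Fallback:** it sets out from 6 and returns at 8, replacing the formyl group by an acetyl group, whose methyl migrates so poorly that only the aryl shift remains. MeMgBr (excess, THF, −40 to 0 °C) would give 1-[2,4-dibromo-6-(3,6-dibromo-2-hydroxyphenoxy)phenyl]ethan-1-ol F9 (racemic). MnO2 in CH2Cl2 would oxidize it to 1-[2,4-dibromo-6-(3,6-dibromo-2-hydroxyphenoxy)phenyl]ethan-1-one F10. CF3CO3H (from (CF3CO)2O and urea–H2O2, Na2HPO4, CH2Cl2) would give 2,4-dibromo-6-(3,6-dibromo-2-hydroxyphenoxy)phenyl acetate F11, and K2CO3 in MeOH at rt would release 8.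

## Further compounds

F1 | step 1 | dimethyl (2,5-dibromophenyl)boronate | COB(OC)c1cc(Br)ccc1Br
F2 | step 1 | 2,5-dibromophenol | Oc1cc(Br)ccc1Br
F3 | step 1 | 3,6-dibromo-2-hydroxybenzaldehyde | O=Cc1c(Br)ccc(Br)c1O
F4 | step 1 | 3,6-dibromo-2-hydroxyphenyl formate | O=COc1c(Br)ccc(Br)c1O
F0 | step 2 | none | none
F5 | step 3 | 3,6-dibromo-2-methoxyphenol | COc1c(Br)ccc(Br)c1O
F6 | step 3 | 2,4-dibromo-6-(3,6-dibromo-2-methoxyphenoxy)benzaldehyde | COc1c(Br)ccc(Br)c1Oc1cc(Br)cc(Br)c1C=O
F7 | step 3 | 2,4-dibromo-6-(3,6-dibromo-2-methoxyphenoxy)phenyl formate | COc1c(Br)ccc(Br)c1Oc1cc(Br)cc(Br)c1OC=O
F8 | step 3 | 2,4-dibromo-6-(3,6-dibromo-2-methoxyphenoxy)phenol | COc1c(Br)ccc(Br)c1Oc1cc(Br)cc(Br)c1O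
F9 | step 4 | 1-[2,4-dibromo-6-(3,6-dibromo-2-hydroxyphenoxy)phenyl]ethan-1-ol (racemic) | CC(O)c1c(Br)cc(Br)cc1Oc1c(Br)ccc(Br)c1O
F10 | step 4 | 1-[2,4-dibromo-6-(3,6-dibromo-2-hydroxyphenoxy)phenyl]ethan-1-one | CC(=O)c1c(Br)cc(Br)cc1Oc1c(Br)ccc(Br)c1O
F11 | step 4 | 2,4-dibromo-6-(3,6-dibromo-2-hydroxyphenoxy)phenyl acetate | CC(=O)Oc1c(Br)cc(Br)cc1Oc1c(Br)ccc(Br)c1O
A1 | alternative 1 | 3,5-dibromo-2-methoxyphenol | COc1c(Br)cc(Br)cc1O
A2 | alternative 1 | 2-(3,5-dibromo-2-methoxyphenoxy)-4,4,5,5-tetramethyl-1,3,2-dioxaborolane | COc1c(Br)cc(Br)cc1OB1OC(C)(C)C(C)(C)O1
A3 | alternative 1 | 3,6-dibromo-2-(trimethylsilyl)phenyl trifluoromethanesulfonate | C[Si](C)(C)c1c(Br)ccc(Br)c1OS(=O)(=O)C(F)(F)F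
A4 | alternative 1 | 3,6-dibromobenzyne (1,4-dibromo-2,3-didehydrobenzene) | BrC1=CC=C(Br)C#C1
A5 | alternative 1 | 2-[3,6-dibromo-2-(3,5-dibromo-2-methoxyphenoxy)phenyl]-4,4,5,5-tetramethyl-1,3,2-dioxaborolane | COc1c(Br)cc(Br)cc1Oc1c(Br)ccc(Br)c1B1OC(C)(C)C(C)(C)O1
A6 | alternative 2 | 3,6-dibromo-2-hydroxybenzaldehyde | O=Cc1c(Br)ccc(Br)c1O
A7 | alternative 2 | 2,4-dibromo-6-(3,6-dibromo-2-formylphenoxy)benzaldehyde | O=Cc1c(Br)cc(Br)cc1Oc1c(Br)ccc(Br)c1C=O
A8 | alternative 2 | 2,4-dibromo-6-(3,6-dibromo-2-formyloxyphenoxy)phenyl formate | O=COc1c(Br)cc(Br)cc1Oc1c(Br)ccc(Br)c1OC=O
A9 | alternative 3 | 2-(3,5-dibromo-2-methoxyphenoxy)cyclohex-2-en-1-one | COc1c(Br)cc(Br)cc1OC1=CCCCC1=O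
A10 | alternative 3 | 3,6-dibromo-2-(3,5-dibromo-2-methoxyphenoxy)phenol | COc1c(Br)cc(Br)cc1Oc1c(Br)ccc(Br)c1O
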